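You asked for a quick number on the ochre flask and suspected it had stalled, so I decided to treat chain length as a conversion of the chain reading rather than integrate anything.

| setting | ochre | flask |
|---|---|---|
| free monomer | 0.30 M | 0.30 M |
| protic impurity | 0.30 M | 0.300 M |
| initiator | 1 mol% | 1 mol% |
| remark | the very flask that is asked about, followed so far |  |
| time |  | 10 d |

- ochre (time / d: monomer in chains / %, free monomer / %): 0.167: 1.6, 94.1; 0.500: 16.0, 78.7; 0.833: 24.8, 64.0; 1.25: 35.9, 52.8; 1.67: 41.3, 42.7; 2.50: 49.0, 30.5; 3.00: 49.6, 27.7

(each reading ± 1 percentage point)

- the average divides the monomer in chains by the number of chains begun, living and dead together
- the numbers in the tables scatter by 1 percentage point (one standard deviation)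
- on the list of suspects stand: free monomer + living end -> monomer in chains + living end; free monomer + initiator -> living end + monomer in chains; protic impurity + free monomer -> quenched substrate; monomer in chains + living end -> free monomer + living end; living end + monomer in chains -> dead end
- the earlier runs do not show the number of chains; that part of a forecast is a guess

1. whether the average number of monomer units in a chain (chains begun, living or dead) reaches 10 by 10 d (yes / no)
2. average number of monomer units in a chain (chains begun, living or dead) at 10 d

I defined the full length n, the units per chain if the whole charge stood in chains and each initiator had begun one chain: n = 100. The length is then n times u, the fraction of the charge in chains. This assumes every initiator began a chain, which is a guess because chains were not counted.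

I replaced the flat end of the curve by its mean, taking the readings at 2.50 d and 3.00 d: u = 49.3%. That gave a length of 49.3 at 10 d, so my answer was yes, with the length above the 10 wanted. Scatter put 0.707 units on that mean. Free monomer and monomer in chains together stood at 77.3% at the last reading, and I read the gap as monomer going to quenched substrate, so the plateau could sag by an amount those points did not show.

The forecast said yes, on the ground that “DP already exceeds 10”, and gave 40 in a range of 30 to 54, below my figure.

The ochre flask gave yes, with 47.3 units at 10 d, against my 49.3.

    free monomer + living end → monomer in chains + living end, rate k1*[living end]*[free monomer] (k = 0.160 L mol⁻¹ min⁻¹)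
    free monomer + initiator → living end + monomer in chains (k = 0.0110 L mol⁻¹ min⁻¹)
    protic impurity + free monomer → quenched substrate (k = 3.90 × 10⁻⁴ L mol⁻¹ min⁻¹)
    monomer in chains + living end → free monomer + living end, rate k4*[living end] as long as [monomer in chains] is above zero (k = 0.00990 min⁻¹)
    living end + monomer in chains → dead end (k = 9.40 × 10⁻⁴ L mol⁻¹ min⁻¹)

At 10 d in the ochre flask, monomer in chains was being made at 0.673 of the rate at which it was used up, each step taken net, after a length of 51.3 at 5.00 d. I used n once more on the same flask at 100 d, where initiator stood at 0% and monomer in chains at 41.0%. That gave a length of 41.0, with free monomer at 0.0316%.

All runs come from a simulation for an exercise; the scatter is artificial.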